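Ring C of the target is a 2,3-trans chroman, and its O1–C2 and C3–C4 bonds are cut so that the molecule falls into two finished aryl gallates: a ring-A salicyl alcohol carrying the 5-O-gallate and an (E)-styryl pinacolboronate of ring B carrying the 4'-O-gallate. An acid-released ortho-quinone methide and the alkenylboronate are joined in one chiral-phosphoric-acid-catalysed [4+2] cycloaddition that closes ring C, places the aryl group at C2 and boron at C3 trans to each other and fixes both stereocentres. The feature exploited is the O1–C8a/C4a–C4 salicyl pattern of ring A next to the trans C2–C3 unit. Stereoretentive C–B oxidation and global hydrogenolysis finish the synthesis.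

Key step: step 6

Assumption: the sense of induction of the phosphoric acid cannot be assigned in advance; the route is written for the enantiomer that leads to 10.

Remark: 10 is (2S,3S) only because the boron-bearing C3 ranks below the aryl carbon at C2; its spatial arrangement is that of (2R,3S)-configured 11 and 12.

Step 1
Reactants: 1 2,4,6-trihydroxybenzaldehyde
Product: 2 4-(benzyloxy)-2,6-dihydroxybenzaldehyde
Conditions: BnBr (1.0 equiv), KHCO3 (1.1 equiv), DMF, 40 °C
Reagents that add atoms: benzyl bromide, BrCc1ccccc1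
Why: Williamson etherification under weak-base control; the 4-hydroxyl, para to the formyl group and not hydrogen-bonded, is the most acidic and most exposed, whereas the 2- and 6-hydroxyls are chelated to the carbonyl oxygen, so one equivalent of benzyl bromide should alkylate O4 first.

Step 2
Reactants: 2 4-(benzyloxy)-2,6-dihydroxybenzaldehyde (1.3 equiv); 3 3,4,5-tris(benzyloxy)benzoic acid
Product: 4 5-(benzyloxy)-2-formyl-3-hydroxyphenyl 3,4,5-tris(benzyloxy)benzoate
Conditions: N,N'-diisopropylcarbodiimide, DMAP (cat.), CH2Cl2/THF, 0 °C to rt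
Reagents that add atoms: none
Why: Steglich esterification; the two phenols of 2 are equivalent, so only one mono-ester can form, and after the first acylation the remaining hydroxyl is the sole partner of the formyl hydrogen bond in a more hindered ring, which together with the excess of 2 should hold the reaction at the mono-gallate.

Step 3
Reactants: 4 5-(benzyloxy)-2-formyl-3-hydroxyphenyl 3,4,5-tris(benzyloxy)benzoate
Product: 5 5-(benzyloxy)-3-hydroxy-2-(hydroxymethyl)phenyl 3,4,5-tris(benzyloxy)benzoate
Conditions: NaBH4, CeCl3·7H2O, THF/MeOH, −40 °C, 20 min; AcOH quench at −40 °C; crude product used at once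
Reagents that add atoms: none
Why: Luche-type borohydride reduction of the aldehyde; at −40 °C hydride addition to the formyl group should be much faster than attack of the new benzylic oxygen on the neighbouring aryl ester, and the cold acidic quench removes base before O-to-O acyl shift or quinone methide over-reduction can start, while benzyl ethers and the aryl ester are inert to NaBH4 under these conditions.

Step 4
Reactants: 6 3-(benzyloxy)-4-hydroxybenzaldehyde; 3 3,4,5-tris(benzyloxy)benzoic acid
Product: 7 2-(benzyloxy)-4-formylphenyl 3,4,5-tris(benzyloxy)benzoate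
Conditions: N,N'-diisopropylcarbodiimide, DMAP (cat.), CH2Cl2, rt
Reagents that add atoms: none
Why: Steglich esterification of the only free hydroxyl; the aldehyde and the benzyl ether do not react with the carbodiimide-activated acid.

Step 5
Reactants: 7 2-(benzyloxy)-4-formylphenyl 3,4,5-tris(benzyloxy)benzoate
Product: 8 2-(benzyloxy)-4-[(E)-2-(4,4,5,5-tetramethyl-1,3,2-dioxaborolan-2-yl)ethenyl]phenyl 3,4,5-tris(benzyloxy)benzoate
Conditions: Cl2CHBpin (2 equiv), CrCl2 (8 equiv), LiI (4 equiv), THF, rt
Reagents that add atoms: 2-(dichloromethyl)-4,4,5,5-tetramethyl-1,3,2-dioxaborolane, ClC(Cl)B1OC(C)(C)C(C)(C)O1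
Why: Takai–Utimoto-type boryl olefination; divalent chromium reduces the dihalomethylboronate (after chloride–iodide exchange) to a geminal dichromium species that adds to the aldehyde and eliminates to the E alkenylboronate under neutral conditions that leave the aryl ester and benzyl ethers untouched.

Step 6
Reactants: 5 5-(benzyloxy)-3-hydroxy-2-(hydroxymethyl)phenyl 3,4,5-tris(benzyloxy)benzoate; 8 2-(benzyloxy)-4-[(E)-2-(4,4,5,5-tetramethyl-1,3,2-dioxaborolan-2-yl)ethenyl]phenyl 3,4,5-tris(benzyloxy)benzoate (1.5 equiv)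
Product: 10 (2S,3S)-7-(benzyloxy)-2-[3-(benzyloxy)-4-{[3,4,5-tris(benzyloxy)benzoyl]oxy}phenyl]-3-(4,4,5,5-tetramethyl-1,3,2-dioxaborolan-2-yl)-3,4-dihydro-2H-chromen-5-yl 3,4,5-tris(benzyloxy)benzoate (2,3-trans), via ortho-quinone methide 9 (not isolated)
Conditions: chiral 3,3'-bis(2,4,6-triisopropylphenyl)-1,1'-binaphthyl-2,2'-diyl hydrogen phosphate (10 mol %) of the sense that gives 10, 3 Å MS, toluene/CH2Cl2, 0 °C to rt, 5 added slowly to 8 and catalyst
Reagents that add atoms: none
Why: Proposed new method: the phosphoric acid ionises the benzylic alcohol of 5 to ortho-quinone methide 9 and stays hydrogen-bonded to its oxygen; the boron-bearing alkene carbon of 8 then bonds to the exocyclic methylene (C3–C4) while the developing benzylic positive charge, stabilised by ring B and by the adjacent C–B bond, is captured by the quinone methide oxygen (O1–C2) in a concerted, asynchronous inverse-demand hetero-Diels–Alder reaction. The closest known reaction type is the Brønsted-acid-catalysed [4+2] cycloaddition of ortho-quinone methides with styrenes to 2-arylchromans, and an alkenylboronate whose aryl group is only weakly donating has not been used as the two-electron partner. Ring C closes as a six-membered ring by [4π+2π] cycloaddition, suprafacial on both components, with both new bonds made in the same event. The trans relation of C2 and C3 follows from the E geometry of 8 because the addition is suprafacial on the alkene, and the absolute configuration of both centres is set together by the chiral phosphate pocket, which exposes one face of the alkene to bound 9. The step needs regioselectivity (aryl at C2, boron at C3), which should be secured because boron is not a π donor and only ring B can stabilise charge at C2. It also needs chemoselectivity over self-alkylation of ring A and over alkenyl transfer from boron, which the deactivating 5-O-ester, the slow addition of 5, the sieves and the weak Lewis acidity of the pinacol ester should provide.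

Step 7
Reactants: 10 (2S,3S)-7-(benzyloxy)-2-[3-(benzyloxy)-4-{[3,4,5-tris(benzyloxy)benzoyl]oxy}phenyl]-3-(4,4,5,5-tetramethyl-1,3,2-dioxaborolan-2-yl)-3,4-dihydro-2H-chromen-5-yl 3,4,5-tris(benzyloxy)benzoate
Product: 11 (2R,3S)-7-(benzyloxy)-2-[3-(benzyloxy)-4-{[3,4,5-tris(benzyloxy)benzoyl]oxy}phenyl]-3-hydroxy-3,4-dihydro-2H-chromen-5-yl 3,4,5-tris(benzyloxy)benzoate
Conditions: NaBO3·4H2O (3 equiv), THF/pH 7 phosphate buffer, 0 °C to rt
Reagents that add atoms: sodium perborate tetrahydrate, [Na+].[O-]OB=O.O.O.O.O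
Why: Boronate oxidation; peroxoborate adds to boron and C3 migrates from boron to oxygen with retention, so the trans C2/C3 relation and the configuration of C3 are kept, while the neutral buffer and the hindered, electron-rich gallate carbonyls should protect the aryl esters from perhydrolysis.

Step 8
Reactants: 11 (2R,3S)-7-(benzyloxy)-2-[3-(benzyloxy)-4-{[3,4,5-tris(benzyloxy)benzoyl]oxy}phenyl]-3-hydroxy-3,4-dihydro-2H-chromen-5-yl 3,4,5-tris(benzyloxy)benzoate
Product: 12 catechin 5,4'-di-O-gallate, (2R,3S)-3,7-dihydroxy-2-[3-hydroxy-4-(3,4,5-trihydroxybenzoyloxy)phenyl]-3,4-dihydro-2H-chromen-5-yl 3,4,5-trihydroxybenzoate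
Conditions: H2 (1 atm), Pd(OH)2/C, THF/MeOH, rt; filtration and evaporation below 30 °C without base
Reagents that add atoms: none
Why: Catalytic hydrogenolysis of the eight benzyl ethers; the aryl esters, the 3-hydroxyl and the C2–O1 bond of the chroman should survive neutral conditions at one atmosphere, and the absence of base avoids a shift of the 4'-gallate to O3'.

Compound list
1 | 2,4,6-trihydroxybenzaldehyde | O=Cc1c(O)cc(O)cc1O | starting material
2 | 4-(benzyloxy)-2,6-dihydroxybenzaldehyde | O=Cc1c(O)cc(OCc2ccccc2)cc1O | intermediate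
3 | 3,4,5-tris(benzyloxy)benzoic acid | O=C(O)c1cc(OCc2ccccc2)c(OCc2ccccc2)c(OCc2ccccc2)c1 | starting material
4 | 5-(benzyloxy)-2-formyl-3-hydroxyphenyl 3,4,5-tris(benzyloxy)benzoate | O=Cc1c(O)cc(OCc2ccccc2)cc1OC(=O)c1cc(OCc2ccccc2)c(OCc2ccccc2)c(OCc2ccccc2)c1 | intermediate
5 | 5-(benzyloxy)-3-hydroxy-2-(hydroxymethyl)phenyl 3,4,5-tris(benzyloxy)benzoate | OCc1c(O)cc(OCc2ccccc2)cc1OC(=O)c1cc(OCc2ccccc2)c(OCc2ccccc2)c(OCc2ccccc2)c1 | intermediate
6 | 3-(benzyloxy)-4-hydroxybenzaldehyde | O=Cc1ccc(O)c(OCc2ccccc2)c1 | starting material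
7 | 2-(benzyloxy)-4-formylphenyl 3,4,5-tris(benzyloxy)benzoate | O=Cc1ccc(OC(=O)c2cc(OCc3ccccc3)c(OCc3ccccc3)c(OCc3ccccc3)c2)c(OCc2ccccc2)c1 | intermediate
8 | 2-(benzyloxy)-4-[(E)-2-(4,4,5,5-tetramethyl-1,3,2-dioxaborolan-2-yl)ethenyl]phenyl 3,4,5-tris(benzyloxy)benzoate | CC1(C)OB(/C=C/c2ccc(OC(=O)c3cc(OCc4ccccc4)c(OCc4ccccc4)c(OCc4ccccc4)c3)c(OCc3ccccc3)c2)OC1(C)C | intermediate
9 | ortho-quinone methide, 3-(benzyloxy)-6-methylidene-5-oxocyclohexa-1,3-dien-1-yl 3,4,5-tris(benzyloxy)benzoate | C=C1C(=O)C=C(OCc2ccccc2)C=C1OC(=O)c1cc(OCc2ccccc2)c(OCc2ccccc2)c(OCc2ccccc2)c1 | intermediate (not isolated)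
10 | (2S,3S)-7-(benzyloxy)-2-[3-(benzyloxy)-4-{[3,4,5-tris(benzyloxy)benzoyl]oxy}phenyl]-3-(4,4,5,5-tetramethyl-1,3,2-dioxaborolan-2-yl)-3,4-dihydro-2H-chromen-5-yl 3,4,5-tris(benzyloxy)benzoate (2,3-trans) | O=C(Oc1ccc([C@H]2Oc3cc(OCc4ccccc4)cc(OC(=O)c4cc(OCc5ccccc5)c(OCc5ccccc5)c(OCc5ccccc5)c4)c3C[C@@H]2B6OC(C)(C)C(C)(C)O6)cc1OCc1ccccc1)c1cc(OCc2ccccc2)c(OCc2ccccc2)c(OCc2ccccc2)c1 | intermediate
11 | (2R,3S)-7-(benzyloxy)-2-[3-(benzyloxy)-4-{[3,4,5-tris(benzyloxy)benzoyl]oxy}phenyl]-3-hydroxy-3,4-dihydro-2H-chromen-5-yl 3,4,5-tris(benzyloxy)benzoate | O=C(Oc1ccc([C@H]2Oc3cc(OCc4ccccc4)cc(OC(=O)c4cc(OCc5ccccc5)c(OCc5ccccc5)c(OCc5ccccc5)c4)c3C[C@@H]2O)cc1OCc1ccccc1)c1cc(OCc2ccccc2)c(OCc2ccccc2)c(OCc2ccccc2)c1 | intermediate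
12 | catechin 5,4'-di-O-gallate, (2R,3S) | O=C(Oc1ccc([C@H]2Oc3cc(O)cc(OC(=O)c4cc(O)c(O)c(O)c4)c3C[C@@H]2O)cc1O)c1cc(O)c(O)c(O)c1 | target

Total step count: 8. Longest linear sequence: 6 steps (steps 1, 2, 3, 6, 7, 8); steps 4 and 5 form the ring-B branch that joins at step 6.

Steps most likely to fail

Step 6. The cycloaddition may be overtaken by transfer of the alkenyl group from boron to C4 with loss of boron, by self-alkylation or dimerisation of the quinone methide, or by acid-promoted shift of the 5-O-acyl group onto the benzylic oxygen. Facial selectivity may also be low because the alkene has no hydrogen-bonding anchor. The fallback uses known chemistry and sets out from aldehyde 4 and boronate 8. Oxidative removal of pinacol from 8 (NaIO4, NH4OAc, acetone/H2O, rt) should give [(E)-2-(3-(benzyloxy)-4-{[3,4,5-tris(benzyloxy)benzoyl]oxy}phenyl)ethenyl]boronic acid F1. An amine-promoted Petasis-type condensation of F1 with salicylaldehyde 4 (Bn2NH cat., dioxane, 80 °C), followed in the same flask by loss of the amine and 6π-electrocyclisation, should give the racemic flav-3-ene 7-(benzyloxy)-2-[3-(benzyloxy)-4-{[3,4,5-tris(benzyloxy)benzoyl]oxy}phenyl]-2H-chromen-5-yl 3,4,5-tris(benzyloxy)benzoate F2. Enantioselective protoboration of F2 catalysed by monovalent copper (CuCl, a chiral bisphosphine such as Ph-BPE, B2pin2, NaOtBu cat., MeOH, THF, 0 °C) is a known reaction of cyclic styrene-type alkenes and would be run here as a kinetic resolution, with the ligand enantiomer chosen so that (2S)-F2 reacts first. It should place boron at C3 anti to the 2-aryl group and hydrogen at C4, and it comes back to the route at 10.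

Step 3. The benzylic oxygen may attack the neighbouring aryl ester (O-to-O acyl shift), and the resulting phenoxide may expel the carboxylate and be reduced further to the 2-methylphenol. The fallback sets out from 4 and avoids an anionic oxygen altogether. Hydrosilylation (Et3SiH, RhCl(PPh3)3 cat., toluene, rt to 50 °C) should give 5-(benzyloxy)-3-hydroxy-2-{[(triethylsilyl)oxy]methyl}phenyl 3,4,5-tris(benzyloxy)benzoate F3. Mild acid (AcOH/THF/H2O, rt) just before the key step would release the alcohol, and any phenolic silyl ether formed alongside would be cleaved in the same treatment. The fallback comes back to the route at 5.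

Step 7. Hydroperoxide may cleave the aryl gallates by perhydrolysis faster than it oxidises the hindered secondary boronate. The fallback sets out from 10 and replaces peroxide at neutral or basic pH by an acidic oxidation of a different boron species. KHF2 (MeOH/H2O, rt) should give potassium (2S,3S)-{7-(benzyloxy)-2-[3-(benzyloxy)-4-{[3,4,5-tris(benzyloxy)benzoyl]oxy}phenyl]-5-{[3,4,5-tris(benzyloxy)benzoyl]oxy}-3,4-dihydro-2H-chromen-3-yl}trifluoroborate F4. Oxidation of F4 with KHSO5 (as 2KHSO5·KHSO4·K2SO4, acetone/H2O, rt, minutes) is a known stereoretentive oxidation of secondary alkyltrifluoroborates and comes back to the route at 11.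

Further compounds
F1 | step 6 | [(E)-2-(3-(benzyloxy)-4-{[3,4,5-tris(benzyloxy)benzoyl]oxy}phenyl)ethenyl]boronic acid | OB(O)/C=C/c1ccc(OC(=O)c2cc(OCc3ccccc3)c(OCc3ccccc3)c(OCc3ccccc3)c2)c(OCc2ccccc2)c1
F2 | step 6 | racemic 7-(benzyloxy)-2-[3-(benzyloxy)-4-{[3,4,5-tris(benzyloxy)benzoyl]oxy}phenyl]-2H-chromen-5-yl 3,4,5-tris(benzyloxy)benzoate | O=C(Oc1ccc(C2C=Cc3c(OC(=O)c4cc(OCc5ccccc5)c(OCc5ccccc5)c(OCc5ccccc5)c4)cc(OCc4ccccc4)cc3O2)cc1OCc1ccccc1)c1cc(OCc2ccccc2)c(OCc2ccccc2)c(OCc2ccccc2)c1
F3 | step 3 | 5-(benzyloxy)-3-hydroxy-2-{[(triethylsilyl)oxy]methyl}phenyl 3,4,5-tris(benzyloxy)benzoate | CC[Si](CC)(CC)OCc1c(O)cc(OCc2ccccc2)cc1OC(=O)c1cc(OCc2ccccc2)c(OCc2ccccc2)c(OCc2ccccc2)c1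
F4 | step 7 | potassium (2S,3S)-{7-(benzyloxy)-2-[3-(benzyloxy)-4-{[3,4,5-tris(benzyloxy)benzoyl]oxy}phenyl]-5-{[3,4,5-tris(benzyloxy)benzoyl]oxy}-3,4-dihydro-2H-chromen-3-yl}trifluoroborate | O=C(Oc1ccc([C@H]2Oc3cc(OCc4ccccc4)cc(OC(=O)c4cc(OCc5ccccc5)c(OCc5ccccc5)c(OCc5ccccc5)c4)c3C[C@@H]2[B-](F)(F)F)cc1OCc1ccccc1)c1cc(OCc2ccccc2)c(OCc2ccccc2)c(OCc2ccccc2)c1.[K+]
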